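L cannot climb for ever in these flasks: Z turns X into L, but from its first moment L is also carried on to E by Q and G, and E goes on to J and back.

    Q + G + L → G + E (k1 = 67 M⁻² s⁻¹, Ea1 = 39.0 kJ mol⁻¹)
    X + Z → Z + L (k2 = 130 M⁻¹ s⁻¹, Ea2 = 40.0 kJ mol⁻¹)
    E ⇌ J (K3 = 0.16, k3 = 0.079 s⁻¹, Ea3 = 89.0 kJ mol⁻¹, ΔH3 = −78.0 kJ mol⁻¹)
    (constants at 35 °C)

| setting | delta | eta | zeta |
|---|---|---|---|
| X | 0.25 M | 0.25 M | 0.25 M |
| Q | 0.450 M | 0.450 M | 0.450 M |
| Z | 1.2 mM | 1.2 mM | 1.2 mM |
| G | 1.2 mM | 1.2 mM | 1.2 mM |
| temperature | 35 °C | 45 °C | 55 °C |
| time | 6.0 s | 6.0 s | 6.0 s |

- constants are those at 35 °C; use the activation energies and enthalpies for any other temperature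

* which of these there is most of at the end, counted by the X in it, delta (L / E / J / X)
* which of these there is most of at the end, counted by the X in it, eta (L / E / J / X)
* which of these there is most of at the end, counted by the X in it, zeta (L / E / J / X)
* the largest of these amounts at the end, in percent of the X charged, delta
* the largest of these amounts at the end, in percent of the X charged, eta
* the largest of these amounts at the end, in percent of the X charged, zeta

Turn the question round: what would keep L from leading? We hold Q at its charge, and Z and G come back unchanged, so each step is pseudo-first-order. X goes at the rate constant of its step times the amount of Z, 0.156 s⁻¹ in delta. L goes at the rate constant of its step times Q times G, 0.0362 s⁻¹ in delta.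

In this picture the height of the top of L is reckoned from their ratio, 4.31 in delta. Raise that ratio to minus one over the ratio less one, and we get 64.3% of the X charged for delta: the ceiling of L, the top of its curve under these two rates. A ratio of 2 gives a ceiling of 50.0%, so in this two-step picture L stays under half of the X below that ratio. Delta stands at twice that mark.

The two activation energies stand close together, at 40.0 kJ mol⁻¹ and 39.0 kJ mol⁻¹. In zeta the rates are 0.404 s⁻¹ and 0.0915 s⁻¹, their ratio is 4.42, and the ceiling is 64.7%. Heat moves the time of the top instead, which is the natural log of the ratio over the difference of the rates. That is 12.2 s in delta, after the end, and 4.75 s in zeta, before it.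

With the eta rates 0.255 s⁻¹ and 0.0584 s⁻¹, and with E and J counted as one pool under E, our hand reckoning names L for delta, L for eta and L for zeta. The amounts are 53.7%, 63.3% and 63.2%.

The forecast named L, L and L, at 54%, 64% and 65%, saying “L stays the largest pool at all three temperatures because it is made several times faster than it is consumed”. Its zeta figure stands above ours.

The flasks give L in delta, L in eta and L in zeta, at 53.9%, 63.8% and 65.0%. At 6.00 s in zeta, L is made at 0.705 of the rate at which it is used up, so that flask has passed its top, and its reading stands level with the ceiling. With 0.0020 M of G and zeta otherwise unchanged, the ratio falls to 2.65 and the ceiling to 55.4%. That flask reads 53.7% of L at 6.00 s.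

All constants are made up; the result is computed.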